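The route rests on cutting ring C of the isoflavan at C3–C4 and O1–C2. The single stereocentre C3 is the α-carbon of a hidden arylacetaldehyde (C2 as the carbonyl, ring B on C3), while C4 and O1 sit ortho on the trioxygenated ring A, i.e. a hidden o-quinone methide. An amine-catalysed enamine/o-quinone methide [4+2] annulation therefore joins both aryl halves, closes ring C as a chroman-2-ol and sets C3 in one operation. Its precursors are a ring A 2-(tosylmethyl)phenol and a ring B (dimethylchromenyl)acetaldehyde, both MOM-protected; reduction, Mitsunobu re-closure and deprotection finish the synthesis.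

Key step: step 10

Remark on the chemistry: the target is read as the (3R)-isoflavan. The absolute sense of induction in step 10 is assigned from the standard shielding model of diarylprolinol silyl ethers and would be checked on the first run; the enantiomeric catalyst is used if it proves opposite.

Step 1
Reactants: 1 5-methoxyresorcinol; 2 N,N-dimethylformamide
Product: 5 2,4-dihydroxy-6-methoxybenzaldehyde, via chloroiminium salt 3 (not isolated), via aryl iminium salt 4 (not isolated)
Conditions: POCl3 (1.2 equiv), 2 (1.5 equiv), MeCN, 0 °C to rt; then H2O, 50 °C; chromatography to remove the isomeric aldehyde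
Reagents that add atoms: water, O
Why: Vilsmeier–Haack formylation: chloroiminium 3, formed from 2 and POCl3, attacks the phloroglucinol-type ring, and the two equivalent carbons flanked by OH and OMe outnumber the single carbon between the two hydroxyls, so 5 should be the major isomer after hydrolysis of 4.

Step 2
Reactants: 5 2,4-dihydroxy-6-methoxybenzaldehyde
Product: 6 2-hydroxy-6-methoxy-4-(methoxymethoxy)benzaldehyde
Conditions: MOMCl (1.05 equiv), K2CO3 (1.5 equiv), acetone, 0 °C to rt
Reagents that add atoms: chloromethyl methyl ether (MOMCl), COCCl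
Why: Williamson etherification; the 2-hydroxyl is held in a hydrogen bond to the formyl group, so the more acidic para hydroxyl should be alkylated selectively by one equivalent of MOMCl.

Step 3
Reactants: 6 2-hydroxy-6-methoxy-4-(methoxymethoxy)benzaldehyde
Product: 7 2-(hydroxymethyl)-3-methoxy-5-(methoxymethoxy)phenol
Conditions: NaBH4 (1.0 equiv), THF–MeOH, 0 °C; pH 7 phosphate buffer quench; crude used at once
Reagents that add atoms: none
Why: Borohydride reduction of the aldehyde; a cold, neutral work-up keeps the electron-rich salicyl alcohol from ionising, and over-reduction is slow at 0 °C.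

Step 4
Reactants: 7 2-(hydroxymethyl)-3-methoxy-5-(methoxymethoxy)phenol
Product: 8 3-methoxy-5-(methoxymethoxy)-2-(tosylmethyl)phenol
Conditions: p-TolSO2H (1.2 equiv), CH2Cl2, 0 °C to rt
Reagents that add atoms: p-toluenesulfinic acid, Cc1ccc(cc1)S(=O)O
Why: SN1-type benzylic substitution: the trioxygenated ring lets the weak sulfinic acid ionise the benzylic alcohol in a non-nucleophilic solvent without cleaving the MOM acetal, and any O-bound sulfinate ester re-ionises, so the S-bound sulfone should accumulate as the thermodynamic product.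

Step 5
Reactants: 9 2,4-dihydroxybenzaldehyde
Product: 10 2-hydroxy-4-(methoxymethoxy)benzaldehyde
Conditions: MOMCl (1.05 equiv), K2CO3 (1.5 equiv), acetone, 0 °C to rt
Reagents that add atoms: chloromethyl methyl ether (MOMCl), COCCl
Why: Williamson etherification, selective for the non-chelated, more acidic 4-hydroxyl for the same reason as in step 2.

Step 6
Reactants: 10 2-hydroxy-4-(methoxymethoxy)benzaldehyde; 11 3-chloro-3-methylbut-1-yne
Product: 12 4-(methoxymethoxy)-2-[(2-methylbut-3-yn-2-yl)oxy]benzaldehyde
Conditions: 11 (2.5 equiv), DBU (3 equiv), CuCl2·2H2O (1 mol%), MeCN, 0 °C to rt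
Reagents that add atoms: none
Why: Copper-catalysed O-propargylation of a phenol with a tertiary propargylic chloride: DBU frees the chelated phenoxide and the copper acetylide ionises to a propargyl cation equivalent that is captured at oxygen, which sidesteps an SN2 reaction at the tertiary carbon.

Step 7
Reactants: 12 4-(methoxymethoxy)-2-[(2-methylbut-3-yn-2-yl)oxy]benzaldehyde
Product: 15 5-(methoxymethoxy)-2,2-dimethyl-2H-chromene-8-carbaldehyde, via allenylphenol 13 (not isolated), via dienone 14 (not isolated)
Conditions: PhNEt2, 190 °C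
Reagents that add atoms: none
Why: Aromatic propargyl Claisen rearrangement onto C3, the only free ortho carbon, then enolisation to 13, a 1,5-hydrogen shift to 14 and oxa-6π electrocyclisation; the gem-dimethyl group accelerates the [3,3] step and the basic solvent protects the MOM ether.

Step 8
Reactants: 15 5-(methoxymethoxy)-2,2-dimethyl-2H-chromene-8-carbaldehyde; 16 (methoxymethyl)triphenylphosphonium chloride
Product: 18 8-(2-methoxyethenyl)-5-(methoxymethoxy)-2,2-dimethyl-2H-chromene (E/Z mixture), via phosphorus ylide 17 (not isolated)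
Conditions: 16 (1.5 equiv), KOtBu (1.45 equiv), THF, 0 °C; then 15, 0 °C to rt
Reagents that add atoms: none
Why: Wittig methoxymethylenation with the non-stabilised ylide 17; the alkene geometry is irrelevant because both enol ethers converge on the same aldehyde.

Step 9
Reactants: 18 8-(2-methoxyethenyl)-5-(methoxymethoxy)-2,2-dimethyl-2H-chromene
Product: 20 2-[5-(methoxymethoxy)-2,2-dimethyl-2H-chromen-8-yl]acetaldehyde, via organomercurial 19 (not isolated)
Conditions: Hg(OAc)2 (1.05 equiv), THF–H2O (10:1), 0 °C; then sat. aq KI, 0 °C to rt; used without storage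
Reagents that add atoms: water, O
Why: Oxymercuration–demercuration hydrolysis of an enol ether: Hg(OAc)2 and water add across the electron-rich O–C=C unit far faster than across the hindered chromene alkene, loss of methanol gives 19, and iodide strips mercury to release the aldehyde at near-neutral pH, which spares the aryl MOM acetal.

Step 10
Reactants: 8 3-methoxy-5-(methoxymethoxy)-2-(tosylmethyl)phenol; 20 2-[5-(methoxymethoxy)-2,2-dimethyl-2H-chromen-8-yl]acetaldehyde
Product: 24 (3R)-5-methoxy-7-(methoxymethoxy)-3-[5-(methoxymethoxy)-2,2-dimethyl-2H-chromen-8-yl]chroman-2-ol (anomeric mixture), via o-quinone methide 21 (not isolated), via enamine 22 (not isolated), via aminal 23 (not isolated)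
Conditions: (R)-α,α-diphenylprolinol trimethylsilyl ether (20 mol%), Na2CO3 (1.2 equiv), CH2Cl2, 0 °C, 8 (1.1 equiv) added slowly; crude taken on cold
Reagents that add atoms: none
Why: Proposed new method: Na2CO3 deprotonates the phenol of 8 and p-toluenesulfinate leaves in a 1,4-elimination to give o-quinone methide 21 at low stationary concentration, while 20 condenses with the amine to the (E)-enamine 22; the α-carbon of 22 adds to the exocyclic CH2 of 21 (Michael-type, driven by rearomatisation, forming C3–C4), the phenoxide closes on the iminium carbon (forming O1–C2) to aminal 23, and hydrolysis releases lactol 24 and the catalyst. The closest known reaction type is the aminocatalytic enamine formal [4+2] of aliphatic aldehydes with o-quinone methides released from 2-(1-sulfonylalkyl)phenols, which gives 3,4-disubstituted chroman-2-ols; untested here is the pairing of a CH2-terminated quinone methide with an α-aryl acetaldehyde, in which the enolisable α-carbon is the sole stereocentre. Ring C closes in a stepwise hetero-[4+2] sense, the second bond by 6-exo-trig attack of oxygen on the iminium carbon. C3 is set under catalyst control: the diphenyl(silyloxy)methyl group shields one face of the s-trans (E)-enamine, and the standard shielding model assigns the 3R product to the (R)-catalyst, the descriptor being reversed relative to simple alkyl aldehydes because here the α-substituent has higher CIP rank than the incoming benzylic carbon. The step needs enantiofacial selectivity only, since regiochemistry follows from the polarity of the quinone methide (carbon to CH2, oxygen to C2), the aryl group of 20 fixes the enamine geometry by conjugation, the 5-OMe and 7-OMOM donors tame the quinone methide and the capped 7-oxygen rules out a para-quinone methide. Closure to the lactol shelters the new α-aryl centre from enolisation until reduction.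

Step 11
Reactants: 24 (3R)-5-methoxy-7-(methoxymethoxy)-3-[5-(methoxymethoxy)-2,2-dimethyl-2H-chromen-8-yl]chroman-2-ol
Product: 25 2-{(2R)-3-hydroxy-2-[5-(methoxymethoxy)-2,2-dimethyl-2H-chromen-8-yl]propyl}-3-methoxy-5-(methoxymethoxy)phenol
Conditions: NaBH4 (2 equiv), THF–MeOH, −20 to 0 °C
Reagents that add atoms: none
Why: Borohydride reduction of a lactol through its open hydroxy aldehyde, which should be reduced at low temperature faster than the α-aryl centre can enolise, so C3 is carried over unchanged and the anomeric centre disappears.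

Step 12
Reactants: 25 2-{(2R)-3-hydroxy-2-[5-(methoxymethoxy)-2,2-dimethyl-2H-chromen-8-yl]propyl}-3-methoxy-5-(methoxymethoxy)phenol
Product: 26 (3R)-5-methoxy-7-(methoxymethoxy)-3-[5-(methoxymethoxy)-2,2-dimethyl-2H-chromen-8-yl]chroman
Conditions: PPh3 (1.3 equiv), DIAD (1.3 equiv), THF, 0 °C to rt
Reagents that add atoms: none
Why: Intramolecular Mitsunobu etherification (6-exo-tet): the only free phenol displaces the activated primary alcohol and re-forms ring C as the cyclic ether, while C3 is not a reacting centre and keeps its configuration.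

Step 13
Reactants: 26 (3R)-5-methoxy-7-(methoxymethoxy)-3-[5-(methoxymethoxy)-2,2-dimethyl-2H-chromen-8-yl]chroman
Product: 27 (3R)-3-(5-hydroxy-2,2-dimethyl-2H-chromen-8-yl)-5-methoxychroman-7-ol (CNP0320659.1)
Conditions: 3 M aq HCl–MeOH, rt to 40 °C
Reagents that add atoms: none
Why: Acid-catalysed acetal methanolysis removes both MOM groups as dimethoxymethane; the aryl methyl ether, the dimethylchromene and the non-enolisable C3 centre should be stable to dilute HCl at this temperature.

Compound list
1 | 5-methoxyresorcinol | COc1cc(O)cc(O)c1 | starting material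
2 | N,N-dimethylformamide | CN(C)C=O | starting material
3 | (chloromethylidene)dimethyliminium dichlorophosphate | C[N+](C)=CCl.[O-]P(=O)(Cl)Cl | intermediate
4 | (2,4-dihydroxy-6-methoxybenzylidene)dimethyliminium dichlorophosphate | C[N+](C)=Cc1c(O)cc(O)cc1OC.[O-]P(=O)(Cl)Cl | intermediate
5 | 2,4-dihydroxy-6-methoxybenzaldehyde | COc1cc(O)cc(O)c1C=O | intermediate
6 | 2-hydroxy-6-methoxy-4-(methoxymethoxy)benzaldehyde | COCOc1cc(O)c(C=O)c(OC)c1 | intermediate
7 | 2-(hydroxymethyl)-3-methoxy-5-(methoxymethoxy)phenol | COCOc1cc(O)c(CO)c(OC)c1 | intermediate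
8 | 3-methoxy-5-(methoxymethoxy)-2-(tosylmethyl)phenol | COCOc1cc(O)c(CS(=O)(=O)c2ccc(C)cc2)c(OC)c1 | intermediate
9 | 2,4-dihydroxybenzaldehyde | O=Cc1ccc(O)cc1O | starting material
10 | 2-hydroxy-4-(methoxymethoxy)benzaldehyde | O=Cc1ccc(OCOC)cc1O | intermediate
11 | 3-chloro-3-methylbut-1-yne | C#CC(C)(C)Cl | starting material
12 | 4-(methoxymethoxy)-2-[(2-methylbut-3-yn-2-yl)oxy]benzaldehyde | O=Cc1ccc(OCOC)cc1OC(C)(C)C#C | intermediate
13 | 2-hydroxy-4-(methoxymethoxy)-3-(3-methylbuta-1,2-dien-1-yl)benzaldehyde | O=Cc1ccc(OCOC)c(C=C=C(C)C)c1O | intermediate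
14 | 4-(methoxymethoxy)-5-(3-methylbut-2-en-1-ylidene)-6-oxocyclohexa-1,3-diene-1-carbaldehyde | O=CC1=CC=C(OCOC)C(=CC=C(C)C)C1=O | intermediate
15 | 5-(methoxymethoxy)-2,2-dimethyl-2H-chromene-8-carbaldehyde | O=Cc1ccc(OCOC)c2c1OC(C)(C)C=C2 | intermediate
16 | (methoxymethyl)triphenylphosphonium chloride | COC[P+](c1ccccc1)(c1ccccc1)c1ccccc1.[Cl-] | starting material
17 | (methoxymethylidene)triphenylphosphorane | COC=P(c1ccccc1)(c1ccccc1)c1ccccc1 | intermediate
18 | 8-(2-methoxyethenyl)-5-(methoxymethoxy)-2,2-dimethyl-2H-chromene, E/Z mixture | COC=Cc1ccc(OCOC)c2c1OC(C)(C)C=C2 | intermediate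
19 | 2-(acetoxymercurio)-2-[5-(methoxymethoxy)-2,2-dimethyl-2H-chromen-8-yl]acetaldehyde | CC(=O)O[Hg]C(C=O)c1ccc(OCOC)c2c1OC(C)(C)C=C2 | intermediate
20 | 2-[5-(methoxymethoxy)-2,2-dimethyl-2H-chromen-8-yl]acetaldehyde | O=CCc1ccc(OCOC)c2c1OC(C)(C)C=C2 | intermediate
21 | 5-methoxy-3-(methoxymethoxy)-6-methylidenecyclohexa-2,4-dien-1-one | C=C1C(=O)C=C(OCOC)C=C1OC | intermediate
22 | (E)-enamine of 20 with (R)-α,α-diphenylprolinol trimethylsilyl ether | C[Si](C)(C)OC(c1ccccc1)(c1ccccc1)[C@H]1CCCN1/C=C/c1ccc(OCOC)c2c1OC(C)(C)C=C2 | intermediate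
23 | (3R)-2-(pyrrolidin-1-yl)chroman aminal carrying the catalyst (C2 epimers) | COc1cc(OCOC)cc2c1C[C@H](c1ccc(OCOC)c3c1OC(C)(C)C=C3)C(O2)N1CCC[C@@H]1C(O[Si](C)(C)C)(c1ccccc1)c1ccccc1 | intermediate
24 | (3R)-5-methoxy-7-(methoxymethoxy)-3-[5-(methoxymethoxy)-2,2-dimethyl-2H-chromen-8-yl]chroman-2-ol, anomeric mixture | COc1cc(OCOC)cc2c1C[C@H](c1ccc(OCOC)c3c1OC(C)(C)C=C3)C(O)O2 | intermediate
25 | 2-{(2R)-3-hydroxy-2-[5-(methoxymethoxy)-2,2-dimethyl-2H-chromen-8-yl]propyl}-3-methoxy-5-(methoxymethoxy)phenol | COc1cc(OCOC)cc(O)c1C[C@H](c1ccc(OCOC)c2c1OC(C)(C)C=C2)CO | intermediate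
26 | (3R)-5-methoxy-7-(methoxymethoxy)-3-[5-(methoxymethoxy)-2,2-dimethyl-2H-chromen-8-yl]chroman | COc1cc(OCOC)cc2c1C[C@H](c1ccc(OCOC)c3c1OC(C)(C)C=C3)CO2 | intermediate
27 | (3R)-3-(5-hydroxy-2,2-dimethyl-2H-chromen-8-yl)-5-methoxychroman-7-ol (CNP0320659.1) | COc1cc(O)cc2c1C[C@H](c1ccc(O)c3c1OC(C)(C)C=C3)CO2 | target

Total step count: 13 steps.
Longest linear sequence: 9 steps (steps 5 to 13, from 2,4-dihydroxybenzaldehyde); the ring A branch (steps 1 to 4) joins at step 10.

Steps most likely to fail

1. Step 10 (proposed new method). The risks are poor facial selectivity with the hindered α-aryl enamine, erosion of the new α-aryl centre through the open aldehyde, and self-condensation of the quinone methide before it is intercepted. The fallback sets C3 by auxiliary-controlled enolate alkylation, a standard isoflavan tactic, and runs from 20 and 6 back to 25. Pinnick oxidation of 20 (NaClO2, NaH2PO4, 2-methylbut-2-ene, t-BuOH–H2O) would give [5-(methoxymethoxy)-2,2-dimethyl-2H-chromen-8-yl]acetic acid F1. Coupling with (R)-4-benzyl-1,3-oxazolidin-2-one (PivCl, Et3N, LiCl, THF) would give the N-acyl oxazolidinone F2. The electrophile comes from 6: allylation of the chelated phenol (allyl bromide, K2CO3, DMF) to 6-methoxy-4-(methoxymethoxy)-2-(prop-2-en-1-yloxy)benzaldehyde F3, NaBH4 reduction to the benzyl alcohol F4, and Appel bromination (CBr4, PPh3, CH2Cl2, −20 °C) to the benzyl bromide F5, which is used at once. Enolisation of F2 with NaN(SiMe3)2 at −78 °C and alkylation with F5 on the face away from the auxiliary benzyl group should give the (R)-configured alkylated imide F6. LiBH4 in wet THF removes the auxiliary to give the primary alcohol F7, and deallylation with Pd(PPh3)4 and morpholine comes back to the route at 25.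

2. Step 4. The risks are oligomerisation of the very electron-rich salicyl alcohol once it ionises and partial loss of the MOM group under acid. The fallback installs the benzylic leaving group without acid, from 6 back to 8. Reductive amination of 6 (Me2NH, NaBH(OAc)3, 1,2-dichloroethane) would give the Mannich base 2-[(dimethylamino)methyl]-3-methoxy-5-(methoxymethoxy)phenol F8. MeI in MeCN would give the trimethylammonium iodide F9. Warming F9 with TolSO2Na in aqueous MeCN exchanges trimethylamine for sulfinate by elimination–addition through 21 and comes back at 8.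

3. Step 6. The risks are stalled O-alkylation of the hydrogen-bonded, hindered 2-hydroxyl and competing elimination of the tertiary chloride. The fallback builds the pyran ring in the opposite bond order, from 10 back to 15. Ortho-selective condensation of 10 with 3-methylbut-2-enal (ethylenediammonium diacetate, xylene, 140 °C) forms the C–C bond at C3 first and dehydrates to dienone 14, which electrocyclises as in step 7. This skips 12 and makes no new compound (F0).

Further compounds
F1 | step 10 | [5-(methoxymethoxy)-2,2-dimethyl-2H-chromen-8-yl]acetic acid | OC(=O)Cc1ccc(OCOC)c2c1OC(C)(C)C=C2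
F2 | step 10 | (4R)-4-benzyl-3-{[5-(methoxymethoxy)-2,2-dimethyl-2H-chromen-8-yl]acetyl}-1,3-oxazolidin-2-one | O=C(Cc1ccc(OCOC)c2c1OC(C)(C)C=C2)N1C(=O)OC[C@H]1Cc1ccccc1
F3 | step 10 | 6-methoxy-4-(methoxymethoxy)-2-(prop-2-en-1-yloxy)benzaldehyde | C=CCOc1cc(OCOC)cc(OC)c1C=O
F4 | step 10 | [2-methoxy-4-(methoxymethoxy)-6-(prop-2-en-1-yloxy)phenyl]methanol | C=CCOc1cc(OCOC)cc(OC)c1CO
F5 | step 10 | 2-(bromomethyl)-1-methoxy-5-(methoxymethoxy)-3-(prop-2-en-1-yloxy)benzene | C=CCOc1cc(OCOC)cc(OC)c1CBr
F6 | step 10 | (4R)-4-benzyl-3-{(2R)-3-[2-methoxy-4-(methoxymethoxy)-6-(prop-2-en-1-yloxy)phenyl]-2-[5-(methoxymethoxy)-2,2-dimethyl-2H-chromen-8-yl]propanoyl}-1,3-oxazolidin-2-one | O=C([C@H](Cc1c(OCC=C)cc(OCOC)cc1OC)c1ccc(OCOC)c2c1OC(C)(C)C=C2)N1C(=O)OC[C@H]1Cc1ccccc1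
F7 | step 10 | (2R)-3-[2-methoxy-4-(methoxymethoxy)-6-(prop-2-en-1-yloxy)phenyl]-2-[5-(methoxymethoxy)-2,2-dimethyl-2H-chromen-8-yl]propan-1-ol | C=CCOc1cc(OCOC)cc(OC)c1C[C@H](c1ccc(OCOC)c2c1OC(C)(C)C=C2)CO
F8 | step 4 | 2-[(dimethylamino)methyl]-3-methoxy-5-(methoxymethoxy)phenol | COCOc1cc(O)c(CN(C)C)c(OC)c1
F9 | step 4 | [2-hydroxy-6-methoxy-4-(methoxymethoxy)phenyl]-N,N,N-trimethylmethanaminium iodide | COCOc1cc(O)c(C[N+](C)(C)C)c(OC)c1.[I-]
F0 | step 6 | none | none
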